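**Plan** (drimane numbering: ring A = C1–C5 and C10, ring B = C5–C10, C11 = the CH2O carbon on C9; TBDPS = tert-butyldiphenylsilyl)
1. Cuts, in retrosynthetic order: the C11–O aryl ether to isofraxidin; C1=C2 of the ring A enone (aldol condensation); C9–C10 of ring B; the lactone bonds C1–O and C5=C10; C6–C7 (aldol).
2. Enabling feature: ring B is the cyclohexene C5–C6–C7=C8–C9–C10, and its C7=C8 alkene lies one carbon from the bond joining tertiary C9 to quaternary C10, which carries C1 as a latent carboxyl. C9–C10 is therefore a Claisen bond, and tying C1 to C7 through oxygen gives a δ-lactone (ring O, C1, C10, C5, C6, C7) with an E-alkenyl arm (C8=C9–C11) on C7.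
3. Forward order: enal plus methyl ketone, aldol, phosphonoacetate, unsaturated lactone, cis lactone, α-methyl lactone; the ring contraction then makes ring B; C1 is taken to the aldehyde, the ketone is unmasked and aldol condensation closes ring A; the coumarin is attached last.
4. Stereochemistry: C7 comes from a reagent-controlled boron aldol; C5 from hydride delivery anti to the C7 arm; C9 and C10 arise together in the boat [3,3] shift, which consumes C7. No centre is epimerisable afterwards.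

Key step: step 8

Assumption: compounds 1, 2, 4, 7 and 20 are bought; lithium and boron enolates that exist only inside one operation are described in the Why lines, whereas the covalent intermediates of step 8 are numbered.

Step 1
Reactants: 1 (TBDPS-oxy)acetaldehyde; 2 2-(triphenylphosphoranylidene)propanal
Product: 3 (E)-4-(TBDPS-oxy)-2-methylbut-2-enal
Conditions: toluene, 80 °C
Reagents that add atoms: none
Why: Wittig olefination with a stabilised formyl ylide, which should give the E trisubstituted enal and so places C7, C8 with its methyl, C9 and C11.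

Step 2
Reactants: 4 3,3-dimethylpentane-2,4-dione
Product: 5 3-methyl-3-(2-methyl-1,3-dioxolan-2-yl)butan-2-one
Conditions: HOCH2CH2OH (1.0 equiv), TsOH·H2O (cat.), benzene, Dean–Stark, reflux
Reagents that add atoms: ethylene glycol, OCCO
Why: acid-catalysed monoketalisation of a symmetric diketone; the second carbonyl, now beside a more crowded quaternary carbon, should react more slowly, so one equivalent of diol should stop at 5.

Step 3
Reactants: 5 3-methyl-3-(2-methyl-1,3-dioxolan-2-yl)butan-2-one; 3 (E)-4-(TBDPS-oxy)-2-methylbut-2-enal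
Product: 6 (5S,6E)-8-(TBDPS-oxy)-5-hydroxy-2,6-dimethyl-2-(2-methyl-1,3-dioxolan-2-yl)oct-6-en-3-one
Conditions: (+)-Ipc2BCl, Et3N, Et2O, 0 °C; then 3, −78 to −20 °C; H2O2, MeOH, pH 7 buffer
Reagents that add atoms: none
Why: boron-mediated aldol addition of a methyl ketone, in which the diisopinocampheylboron enolate of 5 (only its methyl group can enolise) adds 1,2 to the enal through a cyclic transition state whose isopinocampheyl groups select the aldehyde face; (+)-Ipc2BCl is the antipode expected to give the 7S carbinol (drimane C7), and the enantiomeric reagent would serve if the sense proved opposite.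

Step 4
Reactants: 6 (5S,6E)-8-(TBDPS-oxy)-5-hydroxy-2,6-dimethyl-2-(2-methyl-1,3-dioxolan-2-yl)oct-6-en-3-one; 7 2-(diethoxyphosphoryl)acetic acid
Product: 8 (2E,4S)-1-(TBDPS-oxy)-3,7-dimethyl-7-(2-methyl-1,3-dioxolan-2-yl)-6-oxooct-2-en-4-yl 2-(diethoxyphosphoryl)acetate
Conditions: DCC, DMAP (cat.), CH2Cl2, 0 °C to rt
Reagents that add atoms: none
Why: Steglich esterification of the only hydroxyl group under neutral, cold conditions, which should avoid retro-aldol cleavage and β-elimination of the β-hydroxy ketone.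

Step 5
Reactants: 8 (2E,4S)-1-(TBDPS-oxy)-3,7-dimethyl-7-(2-methyl-1,3-dioxolan-2-yl)-6-oxooct-2-en-4-yl 2-(diethoxyphosphoryl)acetate
Product: 9 (6S)-6-[(E)-4-(TBDPS-oxy)but-2-en-2-yl]-4-[2-(2-methyl-1,3-dioxolan-2-yl)propan-2-yl]-5,6-dihydro-2H-pyran-2-one
Conditions: LiCl, i-Pr2NEt, MeCN, rt to 40 °C
Reagents that add atoms: none
Why: intramolecular Horner–Wadsworth–Emmons reaction in its LiCl/amine variant, where the lithium-chelated phosphonate is deprotonated by an amine too weak to enolise the ketone (so β-elimination of the acyloxy group is held back) and the six-membered ring dictates the alkene geometry; C7 is untouched.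

Step 6
Reactants: 9 (6S)-6-[(E)-4-(TBDPS-oxy)but-2-en-2-yl]-4-[2-(2-methyl-1,3-dioxolan-2-yl)propan-2-yl]-5,6-dihydro-2H-pyran-2-one
Product: 10 (4S,6S)-6-[(E)-4-(TBDPS-oxy)but-2-en-2-yl]-4-[2-(2-methyl-1,3-dioxolan-2-yl)propan-2-yl]oxan-2-one (4,6-cis)
Conditions: Cu(OAc)2·H2O (3 mol %), 1,2-bis(diphenylphosphino)benzene (3 mol %), (EtO)2MeSiH, t-BuOH, toluene, rt
Reagents that add atoms: none
Why: conjugate reduction by phosphine-ligated CuH, a catalyst class that reduces β,β-disubstituted enones and enoates even when the β-carbon adjoins a quaternary centre; hydride should enter at C5 axially on the face anti to the pseudo-equatorial C7 arm, leaving the tert-alkyl group cis to the arm, while the arm alkene and the silyl ether are inert.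

Step 7
Reactants: 10 (4S,6S)-6-[(E)-4-(TBDPS-oxy)but-2-en-2-yl]-4-[2-(2-methyl-1,3-dioxolan-2-yl)propan-2-yl]oxan-2-one
Product: 11 (3R,4S,6S)-6-[(E)-4-(TBDPS-oxy)but-2-en-2-yl]-3-methyl-4-[2-(2-methyl-1,3-dioxolan-2-yl)propan-2-yl]oxan-2-one (3,4-trans and 4,6-cis)
Conditions: LiN(i-Pr)2, THF, −78 °C; MeI, −78 to −40 °C
Reagents that add atoms: iodomethane, CI
Why: lactone enolate alkylation, in which iodomethane should approach C10 anti to the neighbouring tert-alkyl group to give the 3,4-trans lactone; this centre is erased in step 8 in any case.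

Step 8
Reactants: 11 (3R,4S,6S)-6-[(E)-4-(TBDPS-oxy)but-2-en-2-yl]-3-methyl-4-[2-(2-methyl-1,3-dioxolan-2-yl)propan-2-yl]oxan-2-one
Product: 14 (1R,2S,6R)-2-[(TBDPS-oxy)methyl]-1,3-dimethyl-6-[2-(2-methyl-1,3-dioxolan-2-yl)propan-2-yl]cyclohex-3-ene-1-carboxylic acid, via silyl ketene acetal 12 (not isolated), via trimethylsilyl ester 13 (not isolated)
Conditions: LiN(i-Pr)2, THF, −78 °C; Me3SiCl–Et3N, −78 °C to rt; toluene, 110 °C; then H2O/MeOH, pH 5
Reagents that add atoms: chlorotrimethylsilane, C[Si](C)(C)Cl (its Me3Si group is carried by 12 and 13 and is lost on work-up)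
Why: LiN(i-Pr)2 removes the only α-hydrogen (C10–H; the ketone is masked) and O-silylation gives the cyclic silyl ketene acetal 12, which on heating should undergo a concerted [3,3]-sigmatropic shift over C10=C1–O–C7–C8=C9, forming C9–C10 and breaking C7–O to give silyl ester 13, hydrolysed to 14 on work-up. The closest known reaction is the Ireland–Claisen ring contraction of alkenyl lactone silyl ketene acetals to cycloalkenecarboxylic acids. Ring B (C5–C6–C7=C8–C9–C10) closes by sigmatropic contraction of the six-membered lactone, not by a cyclisation of Baldwin type, through a boat-like transition state shaped like bicyclo[2.2.2]octane (bridgeheads C7 and C10; bridges O–C1, C5–C6 and C8–C9) that the lactone ring enforces. C10 is set by the C7 stereocentre, because the arm can reach only the lactone face on which it stands, and C9 is set by the E alkene inside the enforced boat, which turns C11 toward the O–C1 bridge, that is syn to the carboxyl and anti to the C10 methyl. The C5 tert-alkyl group, cis to the arm in 11, ends trans to the carboxyl and cis to the C10 methyl, which is the trans-decalin arrangement. The step needs O- rather than C-silylation and a rearrangement faster than loss of the ketene acetal; the fully substituted enolate carbon favours O-silylation, and the ring excludes any chair pathway that would give the C9 epimer.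

Step 9
Reactants: 14 (1R,2S,6R)-2-[(TBDPS-oxy)methyl]-1,3-dimethyl-6-[2-(2-methyl-1,3-dioxolan-2-yl)propan-2-yl]cyclohex-3-ene-1-carboxylic acid
Product: 15 [(1R,2S,6S)-2-[(TBDPS-oxy)methyl]-1,3-dimethyl-6-[2-(2-methyl-1,3-dioxolan-2-yl)propan-2-yl]cyclohex-3-en-1-yl]methanol
Conditions: LiAlH4, THF, 0 °C to reflux
Reagents that add atoms: none
Why: hydride reduction of a hindered tertiary carboxylic acid to the neopentyl alcohol; the dioxolane, the silyl ether and the trisubstituted alkene should be inert to LiAlH4, and no stereocentre is enolisable.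

Step 10
Reactants: 15 [(1R,2S,6S)-2-[(TBDPS-oxy)methyl]-1,3-dimethyl-6-[2-(2-methyl-1,3-dioxolan-2-yl)propan-2-yl]cyclohex-3-en-1-yl]methanol
Product: 16 (1R,2S,6S)-2-[(TBDPS-oxy)methyl]-1,3-dimethyl-6-[2-(2-methyl-1,3-dioxolan-2-yl)propan-2-yl]cyclohex-3-ene-1-carbaldehyde
Conditions: Dess–Martin periodinane, CH2Cl2, rt
Reagents that add atoms: none
Why: Dess–Martin oxidation of a primary neopentyl alcohol to the C1 aldehyde, which has no α-hydrogen and so can neither epimerise nor self-condense.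

Step 11
Reactants: 16 (1R,2S,6S)-2-[(TBDPS-oxy)methyl]-1,3-dimethyl-6-[2-(2-methyl-1,3-dioxolan-2-yl)propan-2-yl]cyclohex-3-ene-1-carbaldehyde
Product: 17 (1R,2S,6S)-2-[(TBDPS-oxy)methyl]-1,3-dimethyl-6-(2-methyl-3-oxobutan-2-yl)cyclohex-3-ene-1-carbaldehyde
Conditions: 1 M aq. HCl, THF, rt
Reagents that add atoms: water, O
Why: acid hydrolysis of the dioxolane to the C3 methyl ketone; the TBDPS ether is stable to dilute aqueous acid, and any keto aldehyde that starts to cyclise converges on 18 in step 12.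

Step 12
Reactants: 17 (1R,2S,6S)-2-[(TBDPS-oxy)methyl]-1,3-dimethyl-6-(2-methyl-3-oxobutan-2-yl)cyclohex-3-ene-1-carbaldehyde
Product: 18 (4aR,5S,8aS)-5-[(TBDPS-oxy)methyl]-1,1,4a,6-tetramethyl-4a,5,8,8a-tetrahydronaphthalen-2(1H)-one
Conditions: NaOMe, MeOH, rt to 40 °C
Reagents that add atoms: none
Why: intramolecular aldol condensation, 6-(enolendo)-exo-trig; the ketone can enolise only toward C2 and the aldehyde has no α-hydrogen, so only the ring A enone C1=C2–C3=O can form, C5, C9 and C10 carry no acidic hydrogen, and early loss of the silyl group would merely anticipate step 13.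

Step 13
Reactants: 18 (4aR,5S,8aS)-5-[(TBDPS-oxy)methyl]-1,1,4a,6-tetramethyl-4a,5,8,8a-tetrahydronaphthalen-2(1H)-one
Product: 19 (4aR,5S,8aS)-5-(hydroxymethyl)-1,1,4a,6-tetramethyl-4a,5,8,8a-tetrahydronaphthalen-2(1H)-one
Conditions: Bu4NF, AcOH, THF, rt
Reagents that add atoms: none
Why: fluoride cleavage of the silyl ether, buffered with acetic acid so that the enone does not meet basic fluoride.

Step 14
Reactants: 19 (4aR,5S,8aS)-5-(hydroxymethyl)-1,1,4a,6-tetramethyl-4a,5,8,8a-tetrahydronaphthalen-2(1H)-one; 20 isofraxidin (7-hydroxy-6,8-dimethoxy-2H-chromen-2-one)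
Product: 21 7-{[(1S,4aS,8aR)-2,5,5,8a-tetramethyl-6-oxo-1,4,4a,5,6,8a-hexahydronaphthalen-1-yl]methoxy}-6,8-dimethoxy-2H-chromen-2-one (CNP0330704.1)
Conditions: PPh3, DIAD, THF, 0 to 40 °C
Reagents that add atoms: none
Why: Mitsunobu etherification of the primary C11 alcohol with the acidic 7-hydroxycoumarin under neutral conditions, which should leave the coumarin lactone and the enone intact; C11 is not a stereocentre.

**Compound list**
1 | (TBDPS-oxy)acetaldehyde | O=CCO[Si](c1ccccc1)(c1ccccc1)C(C)(C)C | starting material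
2 | 2-(triphenylphosphoranylidene)propanal | CC(C=O)=P(c1ccccc1)(c1ccccc1)c1ccccc1 | starting material
3 | (E)-4-(TBDPS-oxy)-2-methylbut-2-enal | O=C/C(C)=C/CO[Si](c1ccccc1)(c1ccccc1)C(C)(C)C | intermediate
4 | 3,3-dimethylpentane-2,4-dione | CC(=O)C(C)(C)C(C)=O | starting material
5 | 3-methyl-3-(2-methyl-1,3-dioxolan-2-yl)butan-2-one | CC(=O)C(C)(C)C1(C)OCCO1 | intermediate
6 | (5S,6E)-8-(TBDPS-oxy)-5-hydroxy-2,6-dimethyl-2-(2-methyl-1,3-dioxolan-2-yl)oct-6-en-3-one | CC1(OCCO1)C(C)(C)C(=O)C[C@H](O)/C(C)=C/CO[Si](c1ccccc1)(c1ccccc1)C(C)(C)C | intermediate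
7 | 2-(diethoxyphosphoryl)acetic acid | CCOP(=O)(CC(=O)O)OCC | starting material
8 | (2E,4S)-1-(TBDPS-oxy)-3,7-dimethyl-7-(2-methyl-1,3-dioxolan-2-yl)-6-oxooct-2-en-4-yl 2-(diethoxyphosphoryl)acetate | CC1(OCCO1)C(C)(C)C(=O)C[C@H](OC(=O)CP(=O)(OCC)OCC)/C(C)=C/CO[Si](c1ccccc1)(c1ccccc1)C(C)(C)C | intermediate
9 | (6S)-6-[(E)-4-(TBDPS-oxy)but-2-en-2-yl]-4-[2-(2-methyl-1,3-dioxolan-2-yl)propan-2-yl]-5,6-dihydro-2H-pyran-2-one | O=C1C=C(C(C)(C)C2(C)OCCO2)C[C@H](O1)/C(C)=C/CO[Si](c1ccccc1)(c1ccccc1)C(C)(C)C | intermediate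
10 | (4S,6S)-6-[(E)-4-(TBDPS-oxy)but-2-en-2-yl]-4-[2-(2-methyl-1,3-dioxolan-2-yl)propan-2-yl]oxan-2-one | O=C1C[C@@H](C(C)(C)C2(C)OCCO2)C[C@H](O1)/C(C)=C/CO[Si](c1ccccc1)(c1ccccc1)C(C)(C)C | intermediate
11 | (3R,4S,6S)-6-[(E)-4-(TBDPS-oxy)but-2-en-2-yl]-3-methyl-4-[2-(2-methyl-1,3-dioxolan-2-yl)propan-2-yl]oxan-2-one | O=C1[C@H](C)[C@@H](C(C)(C)C2(C)OCCO2)C[C@H](O1)/C(C)=C/CO[Si](c1ccccc1)(c1ccccc1)C(C)(C)C | intermediate
12 | (2S,4S)-2-[(E)-4-(TBDPS-oxy)but-2-en-2-yl]-5-methyl-4-[2-(2-methyl-1,3-dioxolan-2-yl)propan-2-yl]-6-(trimethylsilyloxy)-3,4-dihydro-2H-pyran | C[Si](C)(C)OC1=C(C)[C@@H](C(C)(C)C2(C)OCCO2)C[C@H](O1)/C(C)=C/CO[Si](c1ccccc1)(c1ccccc1)C(C)(C)C | intermediate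
13 | trimethylsilyl (1R,2S,6R)-2-[(TBDPS-oxy)methyl]-1,3-dimethyl-6-[2-(2-methyl-1,3-dioxolan-2-yl)propan-2-yl]cyclohex-3-ene-1-carboxylate | CC(C)(C)[Si](c1ccccc1)(c1ccccc1)OC[C@H]1C(C)=CC[C@H](C(C)(C)C2(C)OCCO2)[C@@]1(C)C(=O)O[Si](C)(C)C | intermediate
14 | (1R,2S,6R)-2-[(TBDPS-oxy)methyl]-1,3-dimethyl-6-[2-(2-methyl-1,3-dioxolan-2-yl)propan-2-yl]cyclohex-3-ene-1-carboxylic acid | CC(C)(C)[Si](c1ccccc1)(c1ccccc1)OC[C@H]1C(C)=CC[C@H](C(C)(C)C2(C)OCCO2)[C@@]1(C)C(=O)O | intermediate
15 | [(1R,2S,6S)-2-[(TBDPS-oxy)methyl]-1,3-dimethyl-6-[2-(2-methyl-1,3-dioxolan-2-yl)propan-2-yl]cyclohex-3-en-1-yl]methanol | CC(C)(C)[Si](c1ccccc1)(c1ccccc1)OC[C@H]1C(C)=CC[C@H](C(C)(C)C2(C)OCCO2)[C@@]1(C)CO | intermediate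
16 | (1R,2S,6S)-2-[(TBDPS-oxy)methyl]-1,3-dimethyl-6-[2-(2-methyl-1,3-dioxolan-2-yl)propan-2-yl]cyclohex-3-ene-1-carbaldehyde | CC(C)(C)[Si](c1ccccc1)(c1ccccc1)OC[C@H]1C(C)=CC[C@H](C(C)(C)C2(C)OCCO2)[C@@]1(C)C=O | intermediate
17 | (1R,2S,6S)-2-[(TBDPS-oxy)methyl]-1,3-dimethyl-6-(2-methyl-3-oxobutan-2-yl)cyclohex-3-ene-1-carbaldehyde | CC(C)(C)[Si](c1ccccc1)(c1ccccc1)OC[C@H]1C(C)=CC[C@H](C(C)(C)C(C)=O)[C@@]1(C)C=O | intermediate
18 | (4aR,5S,8aS)-5-[(TBDPS-oxy)methyl]-1,1,4a,6-tetramethyl-4a,5,8,8a-tetrahydronaphthalen-2(1H)-one | CC(C)(C)[Si](c1ccccc1)(c1ccccc1)OC[C@H]1C(C)=CC[C@@H]2C(C)(C)C(=O)C=C[C@]21C | intermediate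
19 | (4aR,5S,8aS)-5-(hydroxymethyl)-1,1,4a,6-tetramethyl-4a,5,8,8a-tetrahydronaphthalen-2(1H)-one | OC[C@H]1C(C)=CC[C@@H]2C(C)(C)C(=O)C=C[C@]21C | intermediate
20 | isofraxidin (7-hydroxy-6,8-dimethoxy-2H-chromen-2-one) | COc1cc2ccc(=O)oc2c(OC)c1O | starting material
21 | 7-{[(1S,4aS,8aR)-2,5,5,8a-tetramethyl-6-oxo-1,4,4a,5,6,8a-hexahydronaphthalen-1-yl]methoxy}-6,8-dimethoxy-2H-chromen-2-one | COc1cc2ccc(=O)oc2c(OC)c1OC[C@H]1C(C)=CC[C@@H]2C(C)(C)C(=O)C=C[C@]21C | target

**Step count and risks**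

Total steps: 14. Longest linear sequence: 13 steps (4 to 21 through steps 2 to 14; the branch 1 + 2 to 3 joins at step 3).

Steps most likely to fail:

Step 8. Both ends of the new C9–C10 bond are substituted, so the boat rearrangement may need more heat than the silyl ketene acetal tolerates. The ketene acetal could then be lost by proton return to 11, by C-silylation or by fragmentation before it rearranges. The fallback keeps the bond construction but uses a neutral, thermally robust allyl vinyl ether in place of an ester enolate derivative. It sets out from 11. Reduction with i-Bu2AlH in toluene at −78 °C should give the lactol (3R,4S,6S)-6-[(E)-4-(TBDPS-oxy)but-2-en-2-yl]-3-methyl-4-[2-(2-methyl-1,3-dioxolan-2-yl)propan-2-yl]oxan-2-ol F1. Dehydration with MeSO2Cl and Et3N in CH2Cl2 should give the cyclic enol ether (2S,4S)-2-[(E)-4-(TBDPS-oxy)but-2-en-2-yl]-5-methyl-4-[2-(2-methyl-1,3-dioxolan-2-yl)propan-2-yl]-3,4-dihydro-2H-pyran F2. Heating F2 in xylene at 180 to 200 °C in base-washed glass is the thermal Claisen ring contraction of a 2-alkenyl-3,4-dihydro-2H-pyran to a cyclohex-3-enecarbaldehyde. It passes through the same enforced boat and should deliver aldehyde 16 directly. The route is rejoined at 16, and steps 9 and 10 are no longer needed.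

Step 5. The β-acyloxy ketone 8 may lose its acyloxy group by base-induced β-elimination, or the phosphonate anion may attack the hindered tert-alkyl ketone too slowly, so that ring closure is outrun. The fallback forms the C5–C10 bond reductively under non-basic conditions and introduces the alkene afterwards. It sets out from 6. Acylation with bromoacetyl bromide and pyridine in CH2Cl2 at −20 °C should give the bromoacetate (2E,4S)-1-(TBDPS-oxy)-3,7-dimethyl-7-(2-methyl-1,3-dioxolan-2-yl)-6-oxooct-2-en-4-yl 2-bromoacetate F3. SmI2 in THF at −78 °C then effects an intramolecular Reformatsky addition to the ketone, giving the hydroxy lactone (4R,6S)-6-[(E)-4-(TBDPS-oxy)but-2-en-2-yl]-4-hydroxy-4-[2-(2-methyl-1,3-dioxolan-2-yl)propan-2-yl]oxan-2-one F4. Its carbinol configuration is drawn as expected from a chelated chair and is immaterial. Dehydration with MeSO2Cl and Et3N in CH2Cl2 at 0 °C to rt comes back to the route at 9.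

Step 3. Face selection by the diisopinocampheylboron enolate of a methyl ketone may be incomplete, and the minor enantiomer would then be carried through every later step. The fallback replaces the stoichiometric chiral boron enolate by a catalytic Mukaiyama aldol with an open transition state. It sets out from 5. LiN(i-Pr)2 and Me3SiCl in THF at −78 °C should give the silyl enol ether trimethyl{[3-methyl-3-(2-methyl-1,3-dioxolan-2-yl)but-1-en-2-yl]oxy}silane F5. SiCl4, activated by a catalytic chiral bisphosphoramide Lewis base derived from binaphthyl-2,2'-diamine (the antipode chosen for the S carbinol), adds F5 to enal 3 in CH2Cl2 at −78 °C. This reaction class is at its best with conjugated aldehydes. Work-up with aqueous KF/NaHCO3 comes back to the route at 6.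

**Further compounds**
F1 | step 8 | (3R,4S,6S)-6-[(E)-4-(TBDPS-oxy)but-2-en-2-yl]-3-methyl-4-[2-(2-methyl-1,3-dioxolan-2-yl)propan-2-yl]oxan-2-ol (mixture of anomers) | OC1[C@H](C)[C@@H](C(C)(C)C2(C)OCCO2)C[C@H](O1)/C(C)=C/CO[Si](c1ccccc1)(c1ccccc1)C(C)(C)C
F2 | step 8 | (2S,4S)-2-[(E)-4-(TBDPS-oxy)but-2-en-2-yl]-5-methyl-4-[2-(2-methyl-1,3-dioxolan-2-yl)propan-2-yl]-3,4-dihydro-2H-pyran | C1=C(C)[C@@H](C(C)(C)C2(C)OCCO2)C[C@H](O1)/C(C)=C/CO[Si](c1ccccc1)(c1ccccc1)C(C)(C)C
F3 | step 5 | (2E,4S)-1-(TBDPS-oxy)-3,7-dimethyl-7-(2-methyl-1,3-dioxolan-2-yl)-6-oxooct-2-en-4-yl 2-bromoacetate | CC1(OCCO1)C(C)(C)C(=O)C[C@H](OC(=O)CBr)/C(C)=C/CO[Si](c1ccccc1)(c1ccccc1)C(C)(C)C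
F4 | step 5 | (4R,6S)-6-[(E)-4-(TBDPS-oxy)but-2-en-2-yl]-4-hydroxy-4-[2-(2-methyl-1,3-dioxolan-2-yl)propan-2-yl]oxan-2-one | O=C1C[C@@](O)(C(C)(C)C2(C)OCCO2)C[C@H](O1)/C(C)=C/CO[Si](c1ccccc1)(c1ccccc1)C(C)(C)C
F5 | step 3 | trimethyl{[3-methyl-3-(2-methyl-1,3-dioxolan-2-yl)but-1-en-2-yl]oxy}silane | C=C(O[Si](C)(C)C)C(C)(C)C1(C)OCCO1
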